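## The problem

The target is a germacranolide. Its ten-membered carbocycle (C1–C10) holds a Z trisubstituted C1=C10 alkene and an E trisubstituted C4=C5 alkene. It is fused across C6–C7 to an α-methylene-γ-butyrolactone (O6–C12(=O)–C11(=C13H2)–C7). Four contiguous oxygenated stereocentres have to be set: C6 (S, lactone oxygen), C7 (S, fully substituted carbinol), C8 (S, free alcohol) and C9 (R, angelate). C8 and C9 form a threo diol that maps atom for atom onto D-tartaric acid, so these two centres can be bought. An ether oxygen on C8 can then direct the construction of C7 through a chelate, and C7 is the only centre close enough to influence C6. The molecule tolerates little. The 1(10),4-diene cyclises across the ring under acid, the lactone C6–O bond is allylic, the α-methylene lactone is a Michael acceptor, and the angelate isomerises to the tiglate under forcing acylation. The ester must therefore arrive late, and the last deprotections must be neutral or fluoride based. The feature that allows a ring-forming key step is the C4(CH3)=C5H–C6H(O) unit. It is an E allylic alcohol with the methyl group and the carbinol carbon cis, which is the pattern left by syn addition of an aldehyde carbon and a methyl group across a terminal C4≡C5 alkyne.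

## Retrosynthesis

**Ester and last protecting group.** Target 36 is traced back to its O8 4-methoxybenzyl ether 35, and 35 to the 7,9-diol lactone 32 and angelic acid 33. Acylating at the end keeps the Z enoate away from organometallic and nickel chemistry. O8 must stay blocked during this step because O8 and O9 are both secondary. The tertiary O7 hydroxyl can stay free. The forward step needs an acylation that does not isomerise the angeloyl group.

**Lactone.** Diol 32 comes from the fully protected lactone 31 by fluoride. Lactone 31 is opened at C12–O6 and reduced at C12 to the 6,12-diol 28, which comes from the silyl ether 27. Oxidative lactonisation of a 2-methylene-1,4-diol is preferred to carrying an acrylate through the ring closure, because an enoate would compete for nickel and for the organozinc. The reagent must oxidise the primary allylic alcohol and leave the secondary allylic C6 hydroxyl alone. O9 stays silylated so that only O6 can close onto C12.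

**Ring (key disconnection).** Dienol 27 is cut at C5–C6 and at C4–C15. This gives the open-chain ynal 25 and dimethylzinc 26. One operation then closes the ring, makes the E alkene, installs the C15 methyl and creates C6. Neighbouring cuts (C9–C10 or C6–C7) would each leave one of the trisubstituted alkenes to be built separately. Precursor 25 is acyclic and carries only the three centres C7, C8 and C9. The forward reaction has to close a ten-membered ring in the endo sense and must give 6S under the influence of C7.

**C7.** Ynal 25 comes from primary alcohol 24, bis-silyl ether 23 and tertiary alcohol 22. Carbinol 22 is cut at C7–C11 into ketone 17 and the alkenyl bromide 19 (used as its lithium and magnesium derivatives 20 and 21). Adding the C11 unit to a ketone that already holds C6 is the order that lets a chelate through the O8 ether give the required 7-configuration. The reverse order would give the epimer. The C6 oxygen is a silyl ether so that it does not compete for magnesium. O7 is capped as a triethylsilyl ether and not as an acetal ether, since an acetal on a tertiary alcohol would need acid at the end.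

**C6–C7.** Ketone 17 is derived from diol 15 through its mono-silyl ether 16. Diol 15 is cut at C6–C7 to aldehyde 13 and a hydroxymethyl anion equivalent. Aldehyde 13 comes from alcohol 12, which arises by reductive opening of the 4-methoxybenzylidene acetal 11. The acetal protects O7 and O8 while C10 is elaborated and then delivers the 4-methoxybenzyl group to O8, which saves a separate etherification.

**C1=C10.** Enyne 11 is cut at the alkene into methyl ketone 6 and phosphonium salt 9 (from 5-chloropent-1-yne 7). An unstabilised ylide and an α-oxygenated methyl ketone give the Z trisubstituted alkene, with the new chain cis to the oxygenated carbon. The alkyne comes in with the ylide.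

**Chiral pool.** Ketone 6 comes from Weinreb amide 5, ester 4, diol 3 and mono-silyl ether 2 of diethyl D-tartrate 1. Because 1 is C2-symmetric, monosilylation gives one compound. The remaining free hydroxyl then distinguishes the two esters, since only the ester next to it is reduced by borane. The side branch needs 2-bromoprop-2-en-1-ol 18 for 19.

## Roads not taken

**Alternative 1:** The lactone would be annulated last. An acrylate on O6 of a ten-membered C7 ketone would be treated with TiCl4 and Bu4NI, so that iodide adds to the acrylate, the titanium enolate attacks the C7 ketone (forming C7–C11), and DBU eliminates HI to give A1. The merit is real: the tertiary carbinol, the lactone and the exocyclic methylene appear in one operation. No O7 protecting group and no oxidative lactonisation are needed, and the O6 tether delivers C11 intramolecularly. In endgame length this road is better than the chosen one. Its weak points lie before and in the key step. The ten-membered α-acyloxy ketone still has to be made, so the ring problem is only moved. Its C6 hydrogen is α to the ketone and can epimerise or eliminate. TiCl4 would meet a 4-methoxybenzyl ether, an allylic ester and a 1,5-diene prone to transannular reaction. Halo-aldol additions to hindered ketones are also reversible. The chosen plan sets against the shorter endgame a key step that itself builds the ring, and a C7 centre set on an acyclic ketone by a simple chelate.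

**Alternative 2:** The ring would be closed at C9–C10 with the lactone already in place. CrCl2 with catalytic NiCl2 would turn a Z alkenyl iodide at C10 into an alkenylchromium species that adds to a C9 aldehyde, giving A2 with a free 9R hydroxyl. This is a known ring-closing reaction type for medium rings, so the closure is more secure than the chosen nickel reaction. A2 also needs only acylation and one fluoride step to reach the target. Against this, C9 would be created in the closure, so tartrate can no longer supply both C8 and C9, and C8 sits α to the aldehyde where it can epimerise. The acyclic precursor must contain the lactone, the C6/C7 pair and the E C4=C5 alkene, each of which needs its own stereoselective construction. The α-methylene lactone must also survive a large excess of divalent chromium. The chosen plan answers the better precedent of this road in two ways: its key step makes two bonds, the alkene geometry and the methyl branch at once, and it keeps a closure of the same chromium type in reserve at C5–C6.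

**Alternative 3:** A six-membered ring would be expanded by an anionic oxy-Cope rearrangement. The potassium alkoxide (KH, 18-crown-6) of a cyclohexenol bearing two alkenyl arms on adjacent carbons would form C6–C7 and break the C4–C9 bond to give ketone A3. As a way to a ten-membered 1,5-diene this is the most reliable of the four. Ring strain is paid for by the alkoxide, the Z C1=C10 alkene is simply the ring alkene of the cyclohexene, and the E C4=C5 geometry follows from a chair transition state. For this target the cost is high. A3 has no oxygen at C8 and a ketone at C9, so two stereocentres would have to be set on a flexible medium ring. The enolate formed in the rearrangement has the C7 alkoxy group in the β position and can eliminate it. The substrate, with two adjacent fully substituted carbons, has no chiral-pool source. The chosen plan gives up the secure ring formation of this road and gains C8 and C9 from tartrate without later redox steps on the ring.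

Key step: step 18

Remark: germacrane numbering is used for every intermediate. Compounds 4, 5, 6 and 11 are carried as mixtures at the benzylidene acetal carbon and 14, 15 and 16 as mixtures at C7; both centres are erased later (steps 8 and 12).

## Route

Step 1
Reactants: 1 diethyl D-tartrate
Product: 2 diethyl (2S,3S)-2-[(tert-butyldimethylsilyl)oxy]-3-hydroxybutanedioate
Conditions: TBSCl (1.05 equiv), imidazole, DMF, 0 °C
Reagents that add atoms: tert-butyldimethylsilyl chloride, CC(C)(C)[Si](C)(C)Cl
Why: Monosilylation of a C2-symmetric diol; the two hydroxyls are homotopic, so one product forms, and the bulky first silyl ether slows the second silylation. The silylated carbon becomes C9 and the free carbinol C8.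

Step 2
Reactants: 2 mono-silyl tartrate
Product: 3 ethyl (2S,3R)-2-[(tert-butyldimethylsilyl)oxy]-3,4-dihydroxybutanoate
Conditions: BH3·SMe2 (1.1 equiv), NaBH4 (5 mol %), THF, 0 °C to rt; MeOH quench
Reagents that add atoms: none
Why: Hydroxyl-directed borane reduction of an α-hydroxy ester; the alkoxyborane at O8 delivers hydride only to the adjacent ester (C7), so the α-silyloxy ester (C10) survives. No stereocentre is touched; the descriptor at C8 changes only through the priority rules.

Step 3
Reactants: 3 diol ester
Product: 4 ethyl (2S)-2-[(tert-butyldimethylsilyl)oxy]-2-[(4R)-2-(4-methoxyphenyl)-1,3-dioxolan-4-yl]acetate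
Conditions: 4-MeOC6H4CH(OMe)2, PPTS (cat.), CH2Cl2, rt
Reagents that add atoms: 4-methoxybenzaldehyde dimethyl acetal, COc1ccc(C(OC)OC)cc1
Why: Acid-catalysed transacetalisation of a terminal 1,2-diol to the dioxolane, which is faster than lactonisation of the γ-hydroxy ester. The acetal masks O7 and O8 and is the later source of the O8 benzyl ether.

Step 4
Reactants: 4 acetal ester
Product: 5 (2S)-2-[(tert-butyldimethylsilyl)oxy]-N-methoxy-2-[(4R)-2-(4-methoxyphenyl)-1,3-dioxolan-4-yl]-N-methylacetamide
Conditions: MeNH(OMe)·HCl, i-PrMgCl, THF, −20 to 0 °C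
Reagents that add atoms: N,O-dimethylhydroxylamine hydrochloride, CNOC.Cl
Why: Weinreb amide formation from an ester with the magnesium amide; the low temperature and the non-nucleophilic base keep the α-silyloxy centre C9 intact.

Step 5
Reactants: 5 Weinreb amide
Product: 6 (1S)-1-[(tert-butyldimethylsilyl)oxy]-1-[(4R)-2-(4-methoxyphenyl)-1,3-dioxolan-4-yl]propan-2-one
Conditions: MeMgBr (2 equiv), THF, 0 °C
Reagents that add atoms: methylmagnesium bromide, C[Mg]Br
Why: Weinreb ketone synthesis; the chelated tetrahedral intermediate prevents over-addition and gives the C10 methyl ketone with the C14 methyl in place.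

Step 6
Reactants: 7 5-chloropent-1-yne
Product: 9 (pent-4-yn-1-yl)triphenylphosphonium iodide, via 5-iodopent-1-yne 8 (not isolated)
Conditions: NaI, PPh3, MeCN, reflux
Reagents that add atoms: triphenylphosphine, c1ccc(cc1)P(c1ccccc1)c1ccccc1; sodium iodide, [Na+].[I-]
Why: Finkelstein exchange in the flask followed by SN2 quaternisation of triphenylphosphine at the primary iodide; the terminal alkyne is a spectator.

Step 7
Reactants: 6 methyl ketone; 9 phosphonium iodide
Product: 11 (4R)-4-[(1R,2Z)-1-[(tert-butyldimethylsilyl)oxy]-2-methylhept-2-en-6-yn-1-yl]-2-(4-methoxyphenyl)-1,3-dioxolane, via (pent-4-yn-1-ylidene)triphenylphosphorane 10 (not isolated)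
Conditions: 9, NaN(SiMe3)2 (1.0 equiv per salt), THF, −78 to 0 °C; then 6, −78 °C to rt
Reagents that add atoms: none
Why: Wittig olefination of an α-oxygenated methyl ketone with an unstabilised ylide, a combination that gives the Z trisubstituted alkene with the new chain cis to the oxygenated carbon. The phosphonium α-hydrogen is more acidic than the alkyne hydrogen, so one equivalent of base forms the ylide.

Step 8
Reactants: 11 benzylidene acetal
Product: 12 (2R,3R,4Z)-3-[(tert-butyldimethylsilyl)oxy]-2-[(4-methoxybenzyl)oxy]-4-methylnon-4-en-8-yn-1-ol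
Conditions: i-Bu2AlH (4 equiv), CH2Cl2, −78 to 0 °C
Reagents that add atoms: none
Why: Regioselective reductive opening of a 4-methoxybenzylidene acetal; aluminium binds the less hindered primary oxygen, that C–O bond breaks and hydride reduces the oxocarbenium ion, leaving the benzyl ether on O8 and the C7 alcohol free.

Step 9
Reactants: 12 primary alcohol
Product: 13 (2S,3R,4Z)-3-[(tert-butyldimethylsilyl)oxy]-2-[(4-methoxybenzyl)oxy]-4-methylnon-4-en-8-ynal
Conditions: Dess–Martin periodinane, NaHCO3, CH2Cl2, 0 °C to rt
Reagents that add atoms: none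
Why: Dess–Martin oxidation under buffered conditions, which does not epimerise α-alkoxy aldehydes.

Step 10
Reactants: 13 aldehyde
Product: 15 (3R,4R,5Z)-4-[(tert-butyldimethylsilyl)oxy]-3-[(4-methoxybenzyl)oxy]-5-methyldec-5-en-9-yne-1,2-diol, via β-hydroxysilane adduct 14 (not isolated)
Conditions: (i-PrO)Me2SiCH2MgCl (2.5 equiv), THF, −78 to 0 °C; then KF, KHCO3, 30% H2O2, THF/MeOH, rt
Reagents that add atoms: (isopropoxydimethylsilyl)methylmagnesium chloride, CC(C)O[Si](C)(C)C[Mg]Cl; hydrogen peroxide, OO
Why: Nucleophilic hydroxymethylation: Grignard addition of the silylmethyl reagent and Tamao oxidation of the C–Si bond install C6 as a primary alcohol. The configuration of the new carbinol C7 is irrelevant because it is oxidised in step 12.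

Step 11
Reactants: 15 diol
Product: 16 (3R,4R,5Z)-4-[(tert-butyldimethylsilyl)oxy]-3-[(4-methoxybenzyl)oxy]-5-methyl-1-[(triethylsilyl)oxy]dec-5-en-9-yn-2-ol
Conditions: TESCl (1.05 equiv), imidazole, CH2Cl2, −40 °C
Reagents that add atoms: chlorotriethylsilane, CC[Si](Cl)(CC)CC
Why: Selective silylation of the primary over the hindered secondary hydroxyl; the silyl ether on O6 is chosen because it does not coordinate magnesium in step 14.

Step 12
Reactants: 16 secondary alcohol
Product: 17 (3S,4R,5Z)-4-[(tert-butyldimethylsilyl)oxy]-3-[(4-methoxybenzyl)oxy]-5-methyl-1-[(triethylsilyl)oxy]dec-5-en-9-yn-2-one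
Conditions: Dess–Martin periodinane, NaHCO3, CH2Cl2, 0 °C to rt
Reagents that add atoms: none
Why: Dess–Martin oxidation to the C7 ketone under buffered, non-enolising conditions, so that C8 is not epimerised.

Step 13
Reactants: 18 2-bromoprop-2-en-1-ol
Product: 19 [(2-bromoprop-2-en-1-yl)oxy](tert-butyl)dimethylsilane
Conditions: TBSCl, imidazole, CH2Cl2, 0 °C to rt
Reagents that add atoms: tert-butyldimethylsilyl chloride, CC(C)(C)[Si](C)(C)Cl
Why: Standard silylation of a primary allylic alcohol; the bulky silyl group resists oxygen-to-carbon silyl migration in the derived alkenyllithium at −78 °C.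

Step 14
Reactants: 17 ketone; 19 alkenyl bromide
Product: 22 (2R,3S,4R,5Z)-4-[(tert-butyldimethylsilyl)oxy]-2-{3-[(tert-butyldimethylsilyl)oxy]prop-1-en-2-yl}-3-[(4-methoxybenzyl)oxy]-5-methyl-1-[(triethylsilyl)oxy]dec-5-en-9-yn-2-ol, via 2-lithioallyl silyl ether 20 (not isolated), via alkenylmagnesium bromide 21 (not isolated)
Conditions: 19 (3 equiv), t-BuLi (6 equiv), Et2O, −78 °C; MgBr2·OEt2, −78 °C; then 17, Et2O/CH2Cl2, −78 °C
Reagents that add atoms: none
Why: Chelation-controlled (Cram chelate) addition of an alkenyl Grignard reagent to an α-alkoxy ketone: magnesium bridges the carbonyl oxygen and the O8 benzyl ether, and the nucleophile enters from the face of the C8 hydrogen, which sets C7 with the target configuration. The silyl ethers on O6 and O9 do not chelate, and the excess reagent covers deprotonation of the terminal alkyne.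

Step 15
Reactants: 22 tertiary alcohol
Product: 23 (2R,3S,4R,5Z)-4-[(tert-butyldimethylsilyl)oxy]-2-{3-[(tert-butyldimethylsilyl)oxy]prop-1-en-2-yl}-3-[(4-methoxybenzyl)oxy]-5-methyl-1,2-bis[(triethylsilyl)oxy]dec-5-en-9-yne
Conditions: TESOTf, 2,6-lutidine, CH2Cl2, −78 to 0 °C
Reagents that add atoms: triethylsilyl trifluoromethanesulfonate, CC[Si](CC)(CC)OS(=O)(=O)C(F)(F)F
Why: Silyl triflates silylate hindered tertiary alcohols; the O7 silyl ether prevents α-ketol rearrangement and zinc alkoxide formation at the aldehyde stage and can later be removed by fluoride.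

Step 16
Reactants: 23 bis-triethylsilyl ether
Product: 24 (2R,3S,4R,5Z)-4-[(tert-butyldimethylsilyl)oxy]-2-{3-[(tert-butyldimethylsilyl)oxy]prop-1-en-2-yl}-3-[(4-methoxybenzyl)oxy]-5-methyl-2-[(triethylsilyl)oxy]dec-5-en-9-yn-1-ol
Conditions: PPTS (cat.), MeOH/CH2Cl2, 0 °C
Reagents that add atoms: none
Why: Mild acid methanolysis cleaves a primary triethylsilyl ether much faster than a tertiary one or a primary or secondary tert-butyldimethylsilyl ether, so only O6 is released.

Step 17
Reactants: 24 primary alcohol
Product: 25 (2S,3S,4R,5Z)-4-[(tert-butyldimethylsilyl)oxy]-2-{3-[(tert-butyldimethylsilyl)oxy]prop-1-en-2-yl}-3-[(4-methoxybenzyl)oxy]-5-methyl-2-[(triethylsilyl)oxy]dec-5-en-9-ynal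
Conditions: Dess–Martin periodinane, NaHCO3, CH2Cl2, 0 °C to rt
Reagents that add atoms: none
Why: Dess–Martin oxidation of a neopentyl-type primary alcohol; the aldehyde has no α-hydrogen and cannot epimerise.

Step 18
Reactants: 25 ynal; 26 dimethylzinc
Product: 27 (6S,7R,8S,9R,1(10)Z,4E)-9,12-bis[(tert-butyldimethylsilyl)oxy]-8-[(4-methoxybenzyl)oxy]-7-[(triethylsilyl)oxy]germacra-1(10),4,11(13)-trien-6-ol
Conditions: Ni(COD)2 (20 mol %), Me2Zn (3 equiv), THF, 0 °C to rt, 25 added over 8 h by syringe pump (final 2 mM)
Reagents that add atoms: none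
Why: Proposed new method: zerovalent nickel should bind the aldehyde and the terminal alkyne of 25 and undergo oxidative cyclisation to an oxanickelacyclopentene, with the new C5–C6 bond at the unsubstituted alkyne carbon; methyl transfer from zinc to nickel and C–C reductive elimination then place C15 on C4 and release the methylzinc alkoxide of 27. The closest known reactions are the Ni(COD)2-catalysed alkylative cyclisations of ynals with organozincs to five- and six-membered rings and the reductive ynal macrocyclisations with silanes to larger rings; a three-component closure to a ten-membered ring is not known. The ring closes in the endo mode with both alkyne carbons in the ring, the usual sense for a terminal alkyne because the aldehyde carbon bonds to the unhindered terminus; the exo mode would give a nine-membered ring. Syn addition across the alkyne puts C6 and the methyl group cis, which is the E ring alkene. The new centre C6 is controlled by C7: the forming bond is expected anti to the C7–O bond with the ring arm C8 gauche to it, which leads to 6S, and this is a prediction that the experiment has to confirm. The step needs the aldehyde–alkyne pair to react in preference to the two unactivated alkenes, which do not undergo oxidative cyclisation under these conditions, and ring closure to beat oligomerisation. Slow addition at high dilution, the Z C1=C10 alkene and the fully substituted C7 together bring the chain ends close and favour the ring.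

Step 19
Reactants: 27 macrocyclic dienol
Product: 28 (6S,7R,8S,9R,1(10)Z,4E)-9-[(tert-butyldimethylsilyl)oxy]-8-[(4-methoxybenzyl)oxy]-7-[(triethylsilyl)oxy]germacra-1(10),4,11(13)-triene-6,12-diol
Conditions: HF·pyridine, pyridine, THF, 0 °C
Reagents that add atoms: none
Why: Buffered fluoride removes the unhindered primary allylic silyl ether before the hindered secondary one at C9, and the tertiary triethylsilyl ether at C7 is expected to stay. Any material that also loses the C7 silyl group converges at 32, because step 20 tolerates a free tertiary hydroxyl and step 21 removes that group anyway.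

Step 20
Reactants: 28 6,12-diol
Product: 31 (6S,7R,8S,9R,1(10)Z,4E)-9-[(tert-butyldimethylsilyl)oxy]-8-[(4-methoxybenzyl)oxy]-7-[(triethylsilyl)oxy]germacra-1(10),4,11(13)-trien-12,6-olide, via hydroxy enal 29 (not isolated), via lactol 30 (not isolated)
Conditions: TEMPO (20 mol %), PhI(OAc)2 (3 equiv), CH2Cl2, rt
Reagents that add atoms: none
Why: Oxoammonium oxidation is selective for the primary allylic alcohol over the secondary C6 alcohol; the enal is trapped by O6 as the five-membered lactol, which is oxidised further to the α-methylene lactone. O9 is silylated, so no competing lactol can form.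

Step 21
Reactants: 31 protected lactone
Product: 32 (6S,7R,8S,9R,1(10)Z,4E)-7,9-dihydroxy-8-[(4-methoxybenzyl)oxy]germacra-1(10),4,11(13)-trien-12,6-olide
Conditions: Bu4NF, AcOH (1:1), THF, 0 °C to rt
Reagents that add atoms: none
Why: Fluoride cleaves both remaining silyl ethers (secondary at O9, tertiary at O7); buffering with acetic acid suppresses base-induced conjugate addition to the α-methylene lactone.

Step 22
Reactants: 32 7,9-diol lactone; 33 angelic acid
Product: 35 (6S,7R,8S,9R,1(10)Z,4E)-9-(angeloyloxy)-7-hydroxy-8-[(4-methoxybenzyl)oxy]germacra-1(10),4,11(13)-trien-12,6-olide, via angelic 2,4,6-trichlorobenzoic anhydride 34 (not isolated)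
Conditions: 33, 2,4,6-trichlorobenzoyl chloride, Et3N, toluene, rt; then 32, 80 °C
Reagents that add atoms: none
Why: Yamaguchi esterification through the mixed anhydride without a nucleophilic amine catalyst, the conditions under which angelates form with least isomerisation to tiglates. Only the secondary O9 hydroxyl reacts; the tertiary O7 hydroxyl is too hindered and O8 is blocked.

Step 23
Reactants: 35 O8 4-methoxybenzyl ether
Product: 36 (6S,7S,8S,9R,1(10)Z,4E)-9-(angeloyloxy)-7,8-dihydroxygermacra-1(10),4,11(13)-trien-12,6-olide, the target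
Conditions: DDQ, CH2Cl2/pH 7 phosphate buffer (10:1), 0 °C to rt
Reagents that add atoms: none
Why: Oxidative cleavage of the 4-methoxybenzyl ether by hydride abstraction and hydrolysis of the oxocarbenium ion under neutral conditions, which spare the diene, the allylic lactone and the angelate.

## Compound list

1 | diethyl D-tartrate, diethyl (2S,3S)-2,3-dihydroxybutanedioate | CCOC(=O)[C@@H](O)[C@H](O)C(=O)OCC | starting material
2 | diethyl (2S,3S)-2-[(tert-butyldimethylsilyl)oxy]-3-hydroxybutanedioate | CCOC(=O)[C@@H](O[Si](C)(C)C(C)(C)C)[C@H](O)C(=O)OCC | intermediate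
3 | ethyl (2S,3R)-2-[(tert-butyldimethylsilyl)oxy]-3,4-dihydroxybutanoate | CCOC(=O)[C@@H](O[Si](C)(C)C(C)(C)C)[C@H](O)CO | intermediate
4 | ethyl (2S)-2-[(tert-butyldimethylsilyl)oxy]-2-[(4R)-2-(4-methoxyphenyl)-1,3-dioxolan-4-yl]acetate (both acetal epimers) | CCOC(=O)[C@@H](O[Si](C)(C)C(C)(C)C)[C@H]1COC(c2ccc(OC)cc2)O1 | intermediate
5 | (2S)-2-[(tert-butyldimethylsilyl)oxy]-N-methoxy-2-[(4R)-2-(4-methoxyphenyl)-1,3-dioxolan-4-yl]-N-methylacetamide | CON(C)C(=O)[C@@H](O[Si](C)(C)C(C)(C)C)[C@H]1COC(c2ccc(OC)cc2)O1 | intermediate
6 | (1S)-1-[(tert-butyldimethylsilyl)oxy]-1-[(4R)-2-(4-methoxyphenyl)-1,3-dioxolan-4-yl]propan-2-one | CC(=O)[C@@H](O[Si](C)(C)C(C)(C)C)[C@H]1COC(c2ccc(OC)cc2)O1 | intermediate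
7 | 5-chloropent-1-yne | C#CCCCCl | starting material
8 | 5-iodopent-1-yne | C#CCCCI | intermediate
9 | (pent-4-yn-1-yl)triphenylphosphonium iodide | C#CCCC[P+](c1ccccc1)(c1ccccc1)c1ccccc1.[I-] | intermediate
10 | (pent-4-yn-1-ylidene)triphenylphosphorane | C#CCCC=P(c1ccccc1)(c1ccccc1)c1ccccc1 | intermediate
11 | (4R)-4-[(1R,2Z)-1-[(tert-butyldimethylsilyl)oxy]-2-methylhept-2-en-6-yn-1-yl]-2-(4-methoxyphenyl)-1,3-dioxolane | C#CCC/C=C(/C)[C@@H](O[Si](C)(C)C(C)(C)C)[C@H]1COC(c2ccc(OC)cc2)O1 | intermediate
12 | (2R,3R,4Z)-3-[(tert-butyldimethylsilyl)oxy]-2-[(4-methoxybenzyl)oxy]-4-methylnon-4-en-8-yn-1-ol | C#CCC/C=C(/C)[C@@H](O[Si](C)(C)C(C)(C)C)[C@H](OCc1ccc(OC)cc1)CO | intermediate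
13 | (2S,3R,4Z)-3-[(tert-butyldimethylsilyl)oxy]-2-[(4-methoxybenzyl)oxy]-4-methylnon-4-en-8-ynal | C#CCC/C=C(/C)[C@@H](O[Si](C)(C)C(C)(C)C)[C@H](OCc1ccc(OC)cc1)C=O | intermediate
14 | (3R,4R,5Z)-4-[(tert-butyldimethylsilyl)oxy]-1-[dimethyl(propan-2-yloxy)silyl]-3-[(4-methoxybenzyl)oxy]-5-methyldec-5-en-9-yn-2-ol (C2 epimers) | C#CCC/C=C(/C)[C@@H](O[Si](C)(C)C(C)(C)C)[C@H](OCc1ccc(OC)cc1)C(O)C[Si](C)(C)OC(C)C | intermediate
15 | (3R,4R,5Z)-4-[(tert-butyldimethylsilyl)oxy]-3-[(4-methoxybenzyl)oxy]-5-methyldec-5-en-9-yne-1,2-diol (C2 epimers) | C#CCC/C=C(/C)[C@@H](O[Si](C)(C)C(C)(C)C)[C@H](OCc1ccc(OC)cc1)C(O)CO | intermediate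
16 | (3R,4R,5Z)-4-[(tert-butyldimethylsilyl)oxy]-3-[(4-methoxybenzyl)oxy]-5-methyl-1-[(triethylsilyl)oxy]dec-5-en-9-yn-2-ol (C2 epimers) | C#CCC/C=C(/C)[C@@H](O[Si](C)(C)C(C)(C)C)[C@H](OCc1ccc(OC)cc1)C(O)CO[Si](CC)(CC)CC | intermediate
17 | (3S,4R,5Z)-4-[(tert-butyldimethylsilyl)oxy]-3-[(4-methoxybenzyl)oxy]-5-methyl-1-[(triethylsilyl)oxy]dec-5-en-9-yn-2-one | C#CCC/C=C(/C)[C@@H](O[Si](C)(C)C(C)(C)C)[C@H](OCc1ccc(OC)cc1)C(=O)CO[Si](CC)(CC)CC | intermediate
18 | 2-bromoprop-2-en-1-ol | C=C(Br)CO | starting material
19 | [(2-bromoprop-2-en-1-yl)oxy](tert-butyl)dimethylsilane | C=C(Br)CO[Si](C)(C)C(C)(C)C | intermediate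
20 | {3-[(tert-butyldimethylsilyl)oxy]prop-1-en-2-yl}lithium | [Li]C(=C)CO[Si](C)(C)C(C)(C)C | intermediate
21 | {3-[(tert-butyldimethylsilyl)oxy]prop-1-en-2-yl}magnesium bromide | Br[Mg]C(=C)CO[Si](C)(C)C(C)(C)C | intermediate
22 | (2R,3S,4R,5Z)-4-[(tert-butyldimethylsilyl)oxy]-2-{3-[(tert-butyldimethylsilyl)oxy]prop-1-en-2-yl}-3-[(4-methoxybenzyl)oxy]-5-methyl-1-[(triethylsilyl)oxy]dec-5-en-9-yn-2-ol | C#CCC/C=C(/C)[C@@H](O[Si](C)(C)C(C)(C)C)[C@H](OCc1ccc(OC)cc1)[C@](O)(CO[Si](CC)(CC)CC)C(=C)CO[Si](C)(C)C(C)(C)C | intermediate
23 | (2R,3S,4R,5Z)-4-[(tert-butyldimethylsilyl)oxy]-2-{3-[(tert-butyldimethylsilyl)oxy]prop-1-en-2-yl}-3-[(4-methoxybenzyl)oxy]-5-methyl-1,2-bis[(triethylsilyl)oxy]dec-5-en-9-yne | C#CCC/C=C(/C)[C@@H](O[Si](C)(C)C(C)(C)C)[C@H](OCc1ccc(OC)cc1)[C@](O[Si](CC)(CC)CC)(CO[Si](CC)(CC)CC)C(=C)CO[Si](C)(C)C(C)(C)C | intermediate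
24 | (2R,3S,4R,5Z)-4-[(tert-butyldimethylsilyl)oxy]-2-{3-[(tert-butyldimethylsilyl)oxy]prop-1-en-2-yl}-3-[(4-methoxybenzyl)oxy]-5-methyl-2-[(triethylsilyl)oxy]dec-5-en-9-yn-1-ol | C#CCC/C=C(/C)[C@@H](O[Si](C)(C)C(C)(C)C)[C@H](OCc1ccc(OC)cc1)[C@](O[Si](CC)(CC)CC)(CO)C(=C)CO[Si](C)(C)C(C)(C)C | intermediate
25 | (2S,3S,4R,5Z)-4-[(tert-butyldimethylsilyl)oxy]-2-{3-[(tert-butyldimethylsilyl)oxy]prop-1-en-2-yl}-3-[(4-methoxybenzyl)oxy]-5-methyl-2-[(triethylsilyl)oxy]dec-5-en-9-ynal | C#CCC/C=C(/C)[C@@H](O[Si](C)(C)C(C)(C)C)[C@H](OCc1ccc(OC)cc1)[C@](O[Si](CC)(CC)CC)(C=O)C(=C)CO[Si](C)(C)C(C)(C)C | intermediate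
26 | dimethylzinc | C[Zn]C | starting material
27 | (6S,7R,8S,9R,1(10)Z,4E)-9,12-bis[(tert-butyldimethylsilyl)oxy]-8-[(4-methoxybenzyl)oxy]-7-[(triethylsilyl)oxy]germacra-1(10),4,11(13)-trien-6-ol | C=C(CO[Si](C)(C)C(C)(C)C)[C@@]1(O[Si](CC)(CC)CC)[C@@H](O)/C=C(\C)CC/C=C(/C)[C@@H](O[Si](C)(C)C(C)(C)C)[C@@H]1OCc2ccc(OC)cc2 | intermediate
28 | (6S,7R,8S,9R,1(10)Z,4E)-9-[(tert-butyldimethylsilyl)oxy]-8-[(4-methoxybenzyl)oxy]-7-[(triethylsilyl)oxy]germacra-1(10),4,11(13)-triene-6,12-diol | C=C(CO)[C@@]1(O[Si](CC)(CC)CC)[C@@H](O)/C=C(\C)CC/C=C(/C)[C@@H](O[Si](C)(C)C(C)(C)C)[C@@H]1OCc2ccc(OC)cc2 | intermediate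
29 | (6S,7R,8S,9R,1(10)Z,4E)-9-[(tert-butyldimethylsilyl)oxy]-6-hydroxy-8-[(4-methoxybenzyl)oxy]-7-[(triethylsilyl)oxy]germacra-1(10),4,11(13)-trien-12-al | C=C(C=O)[C@@]1(O[Si](CC)(CC)CC)[C@@H](O)/C=C(\C)CC/C=C(/C)[C@@H](O[Si](C)(C)C(C)(C)C)[C@@H]1OCc2ccc(OC)cc2 | intermediate
30 | 12,6-lactol of 29 (C12 epimers; 6S,7R,8S,9R) | C=C1C(O)O[C@H]2/C=C(\C)CC/C=C(/C)[C@@H](O[Si](C)(C)C(C)(C)C)[C@H](OCc3ccc(OC)cc3)[C@@]12O[Si](CC)(CC)CC | intermediate
31 | (6S,7R,8S,9R,1(10)Z,4E)-9-[(tert-butyldimethylsilyl)oxy]-8-[(4-methoxybenzyl)oxy]-7-[(triethylsilyl)oxy]germacra-1(10),4,11(13)-trien-12,6-olide | C=C1C(=O)O[C@H]2/C=C(\C)CC/C=C(/C)[C@@H](O[Si](C)(C)C(C)(C)C)[C@H](OCc3ccc(OC)cc3)[C@@]12O[Si](CC)(CC)CC | intermediate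
32 | (6S,7R,8S,9R,1(10)Z,4E)-7,9-dihydroxy-8-[(4-methoxybenzyl)oxy]germacra-1(10),4,11(13)-trien-12,6-olide | C=C1C(=O)O[C@H]2/C=C(\C)CC/C=C(/C)[C@@H](O)[C@H](OCc3ccc(OC)cc3)[C@@]12O | intermediate
33 | angelic acid, (2Z)-2-methylbut-2-enoic acid | C/C=C(/C)C(=O)O | starting material
34 | (2Z)-2-methylbut-2-enoic 2,4,6-trichlorobenzoic anhydride | C/C=C(/C)C(=O)OC(=O)c1c(Cl)cc(Cl)cc1Cl | intermediate
35 | (6S,7R,8S,9R,1(10)Z,4E)-9-(angeloyloxy)-7-hydroxy-8-[(4-methoxybenzyl)oxy]germacra-1(10),4,11(13)-trien-12,6-olide | C=C1C(=O)O[C@H]2/C=C(\C)CC/C=C(/C)[C@@H](OC(=O)/C(C)=C\C)[C@H](OCc3ccc(OC)cc3)[C@@]12O | intermediate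
36 | (6S,7S,8S,9R,1(10)Z,4E)-9-(angeloyloxy)-7,8-dihydroxygermacra-1(10),4,11(13)-trien-12,6-olide | C=C1C(=O)O[C@H]2/C=C(\C)CC/C=C(/C)[C@@H](OC(=O)/C(C)=C\C)[C@H](O)[C@@]12O | target

## Step count and least certain steps

Total: 23 steps. Longest linear sequence: 21 steps (1–5, 7–12, 14–23); steps 6 and 13 are side branches.

**Step 18 (key step, new method).** The most likely failure is that the ring does not form: the terminal alkyne oligomerises at zerovalent nickel or couples between molecules, because a ten-membered endo closure is strained and slow. Exo closure to a nine-membered ring and poor facial selectivity at C6 are further risks, since nothing but C7 directs the aldehyde face. Fallback with known chemistry, from 24 back to 27: zirconium-catalysed carboalumination of the alkyne of 24 (Me3Al, Cp2ZrCl2, CH2Cl2) and iodinolysis would give the (E)-alkenyl iodide alcohol F1, in which the methyl branch and the alkene geometry are already fixed. Dess–Martin oxidation would give the iodo aldehyde F2. A Nozaki–Hiyama–Kishi closure (CrCl2, catalytic NiCl2, DMSO/THF, high dilution) would then form the same C5–C6 bond and return to 27.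

**Step 7.** Loss of Z selectivity is the main risk, together with enolisation of the α-silyloxy ketone by the basic ylide, which would epimerise C9. Fallback from 9 and 6 back to 11: hydrolysis of 9 with aqueous NaOH would give diphenyl(pent-4-yn-1-yl)phosphine oxide F3. Its dilithio derivative (n-BuLi, 2 equiv, THF, −78 °C) would add to 6 to give separable β-hydroxy phosphine oxides. The diastereomer F4 would be purified and eliminated with KH in DMF. This stepwise Horner–Wittig sequence is stereospecific (syn elimination), so it gives 11 as a single alkene isomer.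

**Step 19.** Non-selective desilylation is the risk: the tertiary triethylsilyl or the secondary tert-butyldimethylsilyl ether may be lost with the primary one, because their rates under buffered fluoride are not far apart. Fallback from 27 back to 32: excess Bu4NF would remove all three silyl groups to give the tetraol F5. TEMPO and PhI(OAc)2 would then convert F5 directly into 32, relying on the preference of the C12 aldehyde for the fused five-membered lactol with O6 over a bridged six-membered lactol with O9.

**Step 22.** Slow acylation of the hindered allylic O9 hydroxyl and Z to E isomerisation of the angeloyl group under forcing conditions are the risks. Fallback from 32 back to 35: esterification of O9 with 2-[bis(2,2,2-trifluoroethoxy)phosphoryl]propanoic acid (EDC·HCl, DMAP) would give the phosphonate ester F6. A Still–Gennari olefination with acetaldehyde (KN(SiMe3)2, 18-crown-6, THF, −78 °C) would then build the Z double bond on the substrate and give 35.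

**Step 23.** The oxidised benzyl group may be captured by the neighbouring C7 hydroxyl before water reaches it, giving a benzylidene acetal, which can be oxidised further to an anisoate. Fallback from 35 back to 36: DDQ under anhydrous conditions (4 Å molecular sieves, CH2Cl2) would make the 7,8-O-(4-methoxybenzylidene) acetal F7 on purpose. Mild hydrolysis (AcOH/H2O/THF, rt) would then release 36.

## Further compounds

F1 | step 18 | (E)-alkenyl iodide alcohol: 24 with the terminal alkyne replaced by an (E)-2-methyl-1-iodovinyl group | I/C=C(\C)CC/C=C(/C)[C@@H](O[Si](C)(C)C(C)(C)C)[C@H](OCc1ccc(OC)cc1)[C@](O[Si](CC)(CC)CC)(CO)C(=C)CO[Si](C)(C)C(C)(C)C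
F2 | step 18 | (E)-alkenyl iodide aldehyde: C6 aldehyde of F1 | I/C=C(\C)CC/C=C(/C)[C@@H](O[Si](C)(C)C(C)(C)C)[C@H](OCc1ccc(OC)cc1)[C@](O[Si](CC)(CC)CC)(C=O)C(=C)CO[Si](C)(C)C(C)(C)C
F3 | step 7 | diphenyl(pent-4-yn-1-yl)phosphine oxide | C#CCCCP(=O)(c1ccccc1)c1ccccc1
F4 | step 7 | β-hydroxy phosphine oxide from F3 and 6, the diastereomer whose syn elimination gives the Z alkene | C#CCC[C@H](P(=O)(c1ccccc1)c1ccccc1)[C@](C)(O)[C@@H](O[Si](C)(C)C(C)(C)C)[C@H]1COC(c2ccc(OC)cc2)O1
F5 | step 19 | (6S,7R,8S,9R,1(10)Z,4E)-8-[(4-methoxybenzyl)oxy]germacra-1(10),4,11(13)-triene-6,7,9,12-tetrol | C=C(CO)[C@@]1(O)[C@@H](O)/C=C(\C)CC/C=C(/C)[C@@H](O)[C@@H]1OCc2ccc(OC)cc2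
F6 | step 22 | O9 2-[bis(2,2,2-trifluoroethoxy)phosphoryl]propanoate of 32 (both epimers at the phosphonate carbon) | C=C1C(=O)O[C@H]2/C=C(\C)CC/C=C(/C)[C@@H](OC(=O)C(C)P(=O)(OCC(F)(F)F)OCC(F)(F)F)[C@H](OCc3ccc(OC)cc3)[C@@]12O
F7 | step 23 | 7,8-O-(4-methoxybenzylidene) acetal of 36 (both acetal epimers) | C=C1C(=O)O[C@H]2/C=C(\C)CC/C=C(/C)[C@@H](OC(=O)/C(C)=C\C)[C@@H]3OC(c4ccc(OC)cc4)O[C@]123
A1 | alternative 1 | 7-hydroxy α-methylene lactone with O8 4-methoxybenzyl and O9 tert-butyldimethylsilyl groups | C=C1C(=O)O[C@H]2/C=C(\C)CC/C=C(/C)[C@@H](O[Si](C)(C)C(C)(C)C)[C@H](OCc3ccc(OC)cc3)[C@@]12O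
A2 | alternative 2 | 7,8-bis(triethylsilyl) germacranolide with free 9R hydroxyl | C=C1C(=O)O[C@H]2/C=C(\C)CC/C=C(/C)[C@@H](O)[C@H](O[Si](CC)(CC)CC)[C@@]12O[Si](CC)(CC)CC
A3 | alternative 3 | (1Z,4E)-cyclodecadien-9-one with C6 silyl ether, C7 methoxymethyl ether and the C11–C13 unit | C=C(COCc2ccc(OC)cc2)[C@@]1(OCOC)[C@@H](O[Si](C)(C)C(C)(C)C)/C=C(\C)CC/C=C(/C)C(=O)C1
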